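**Plan**

- Retrosynthesis: the C15–C5′ bond is cut first (vinylogous aldol), then C13=C14 (olefination back to a C13 methyl ketone), then the C18–O and C8–O bonds, which leads to larixol.
- Forward: the decalin comes intact from larixol and the butenolide ring intact from 4-methylfuran-2(5H)-one, so no ring is built. The side chain is trimmed to the methyl ketone, ring B is hydrated at C8, C18 is hydroxylated, the chain is rebuilt to the C15 aldehyde and the butenolide is joined last.
- Enabling feature: C15 is a CHOH carbon between the oxygen-bearing C14 and C5′, the CH–O ring carbon of the butenolide next to the methyl-bearing C4′. This is the adduct of an α-alkoxy aldehyde (C15) and the 5-position of a 4-methyl-2-silyloxyfuran.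
- Stereochemistry: C5, C6, C9 and C10 come from larixol; C8 from α-face epoxidation and hydride opening; C4 from hydroxyl-directed silylation of the methyl group peri to the 6α-oxygen; C14 from Sharpless epoxidation; C15 from magnesium chelation; C5′ from the open aldol transition state.

Key step: step 16

Remark on assumptions: labdane numbering is used (C1–C20, butenolide C2′–C5′). Larixol, triethyl phosphonoacetate and 4-methylfuran-2(5H)-one are taken as purchased. The acetal carbon of 16 is expected as a mixture of epimers, which is of no consequence, and is left unspecified.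

Step 1
Reactants: 1 larixol (labda-8(17),14-diene-6α,13S-diol)
Product: 2 6α-hydroxy-14,15-dinorlabd-8(17)-en-13-one
Conditions: KMnO4, BnEt3NCl, CH2Cl2/H2O, 0 °C → rt
Reagents that add atoms: none
Why: Permanganate degradation of a tertiary vinyl carbinol (hydroxylation of the vinyl group, then cleavage of the C13–C14 glycol) should give the methyl ketone, as is usual for 13-hydroxylabd-14-enes, while the hindered exocyclic alkene and the 6α-hydroxyl survive at low temperature.

Step 2
Reactants: 2 6α-hydroxy-14,15-dinorlabd-8(17)-en-13-one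
Product: 3 13,13-ethylenedioxy-14,15-dinorlabd-8(17)-en-6α-ol
Conditions: ethylene glycol, PPTS (cat.), benzene, reflux (Dean–Stark)
Reagents that add atoms: ethylene glycol, OCCO
Why: Acid-catalysed ketalization with removal of water masks the ketone for the hydride and C–H functionalization steps, and the mild pyridinium acid should not move the exocyclic alkene.

Step 3
Reactants: 3 13,13-ethylenedioxy-14,15-dinorlabd-8(17)-en-6α-ol
Product: 4 8α,17-epoxy-13,13-ethylenedioxy-14,15-dinorlabdan-6α-ol
Conditions: mCPBA, NaHCO3, CH2Cl2, 0 °C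
Reagents that add atoms: mCPBA, OOC(=O)c1cccc(Cl)c1
Why: Prilezhaev epoxidation of the only alkene should take place on the α face, because the β face of C8 is shielded by the axial C10 methyl group, which places the epoxide oxygen in the equatorial 8α position.

Step 4
Reactants: 4 8α,17-epoxy-13,13-ethylenedioxy-14,15-dinorlabdan-6α-ol
Product: 5 13,13-ethylenedioxy-14,15-dinorlabdane-6α,8α-diol
Conditions: LiAlH4, THF, reflux
Reagents that add atoms: none
Why: Hydride opens the spiro-epoxide by SN2 attack at the primary C17, so the C8–O bond is untouched and the 8α tertiary alcohol with an axial (β) C17 methyl group results; the ketal is inert.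

Step 5
Reactants: 5 13,13-ethylenedioxy-14,15-dinorlabdane-6α,8α-diol
Product: 8 13,13-ethylenedioxy-14,15-dinorlabdane-6α,8α,18-triol, via diethylsilyl ether 6 (not isolated), via oxasilinane 7 (not isolated)
Conditions: Et2SiH2, [Ir(cod)OMe]2 (cat.), THF, rt; then [Rh(cod)Cl]2/Xantphos (cat.), norbornene, THF, 100 °C; then H2O2, KHCO3, THF/MeOH, 50 °C
Reagents that add atoms: hydrogen peroxide, OO
Why: Dehydrogenative silylation of the secondary 6α-hydroxyl gives a hydrosilyl ether whose silicon is delivered by rhodium to the nearest primary C–H bond four carbons from oxygen, the equatorial C18 methyl lying peri to the 6α-oxygen (hydroxyl-directed intramolecular δ-C–H silylation closing a six-membered oxasilinane, no γ-C–H bond being present), and Tamao–Fleming oxidation then gives the 6α,18-diol, which fixes C4.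

Step 6
Reactants: 8 13,13-ethylenedioxy-14,15-dinorlabdane-6α,8α,18-triol
Product: 9 6α,8α,18-tris(tert-butyldimethylsilyloxy)-13,13-ethylenedioxy-14,15-dinorlabdane
Conditions: TBSOTf (excess), 2,6-lutidine, CH2Cl2, 0 °C → rt
Reagents that add atoms: tert-butyldimethylsilyl triflate, CC(C)(C)[Si](C)(C)OS(=O)(=O)C(F)(F)F
Why: The silyl triflate with a hindered pyridine base silylates primary, hindered secondary and tertiary hydroxyls alike, and a ketone dioxolane is stable to these conditions.

Step 7
Reactants: 9 6α,8α,18-tris(tert-butyldimethylsilyloxy)-13,13-ethylenedioxy-14,15-dinorlabdane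
Product: 10 6α,8α,18-tris(tert-butyldimethylsilyloxy)-14,15-dinorlabdan-13-one
Conditions: PPTS, acetone/H2O, 55 °C
Reagents that add atoms: water, O
Why: Acid-catalysed ketal hydrolysis regenerates the methyl ketone under conditions that tert-butyldimethylsilyl ethers, including the neopentyl primary one, should survive.

Step 8
Reactants: 10 6α,8α,18-tris(tert-butyldimethylsilyloxy)-14,15-dinorlabdan-13-one; 11 triethyl phosphonoacetate
Product: 12 ethyl (13E)-6α,8α,18-tris(tert-butyldimethylsilyloxy)labd-13-en-15-oate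
Conditions: NaH, THF, 0 °C → reflux
Reagents that add atoms: none
Why: Horner–Wadsworth–Emmons olefination of the unhindered methyl ketone returns C14 and C15 and should favour the E-enoate (ester trans to the larger C12 chain), the minor Z isomer being removed by chromatography.

Step 9
Reactants: 12 ethyl (13E)-6α,8α,18-tris(tert-butyldimethylsilyloxy)labd-13-en-15-oate
Product: 13 (13E)-6α,8α,18-tris(tert-butyldimethylsilyloxy)labd-13-en-15-ol
Conditions: iBu2AlH, CH2Cl2, −78 °C
Reagents that add atoms: none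
Why: 1,2-Reduction of the conjugated ester by the aluminium hydride gives the allylic alcohol without changing the alkene geometry or the silyl ethers.

Step 10
Reactants: 13 (13E)-6α,8α,18-tris(tert-butyldimethylsilyloxy)labd-13-en-15-ol
Product: 14 (13R,14R)-13,14-epoxy-6α,8α,18-tris(tert-butyldimethylsilyloxy)labdan-15-ol
Conditions: Ti(OiPr)4 (cat.), D-(−)-diethyl tartrate, tBuOOH, 4 Å sieves, CH2Cl2, −20 °C
Reagents that add atoms: tert-butyl hydroperoxide, CC(C)(C)OO
Why: Sharpless asymmetric epoxidation of the E-trisubstituted allylic alcohol is reagent-controlled, and the D-(−)-tartrate should deliver oxygen to the face that gives the (13R,14R)-epoxide (the mirror image of the sense that L-(+)-tartrate gives with geraniol), which fixes C14.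

Step 11
Reactants: 14 (13R,14R)-13,14-epoxy-6α,8α,18-tris(tert-butyldimethylsilyloxy)labdan-15-ol
Product: 15 (14S)-6α,8α,18-tris(tert-butyldimethylsilyloxy)labd-13(16)-ene-14,15-diol
Conditions: Ti(OiPr)4 (2 equiv), CH2Cl2, rt
Reagents that add atoms: none
Why: Titanium bound to the C15 oxygen activates the epoxide, the tertiary C13–O bond breaks and an isopropoxide ligand removes a proton from the C16 methyl group cis to the hydroxymethyl arm (hydroxyl-directed isomerization of a 2,3-epoxy alcohol to an allylic 1,2-diol), so the C14–O bond keeps its configuration and the C13=C16 methylene is formed.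

Step 12
Reactants: 15 (14S)-6α,8α,18-tris(tert-butyldimethylsilyloxy)labd-13(16)-ene-14,15-diol
Product: 16 14,15-O-(4-methoxybenzylidene) acetal of 15
Conditions: 4-MeOC6H4CH(OMe)2, PPTS (cat.), CH2Cl2, rt
Reagents that add atoms: 4-methoxybenzaldehyde dimethyl acetal, COc1ccc(C(OC)OC)cc1
Why: Acid-catalysed transacetalization closes the five-membered benzylidene acetal on the 1,2-diol and leaves the silyl ethers alone.

Step 13
Reactants: 16 14,15-O-(4-methoxybenzylidene) acetal of 15
Product: 17 (14S)-14-(4-methoxybenzyloxy)-6α,8α,18-tris(tert-butyldimethylsilyloxy)labd-13(16)-en-15-ol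
Conditions: iBu2AlH, CH2Cl2, −78 → 0 °C
Reagents that add atoms: none
Why: In this reductive acetal opening the aluminium reagent coordinates the less hindered primary oxygen and delivers hydride to the acetal carbon, which leaves the 4-methoxybenzyl group on the secondary C14 oxygen and frees the C15 hydroxyl.

Step 14
Reactants: 17 (14S)-14-(4-methoxybenzyloxy)-6α,8α,18-tris(tert-butyldimethylsilyloxy)labd-13(16)-en-15-ol
Product: 18 (14S)-14-(4-methoxybenzyloxy)-6α,8α,18-tris(tert-butyldimethylsilyloxy)labd-13(16)-en-15-al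
Conditions: Dess–Martin periodinane, NaHCO3, CH2Cl2, 0 °C
Reagents that add atoms: none
Why: Buffered Dess–Martin oxidation gives the aldehyde under neutral conditions that should avoid epimerization at C14 and migration of the C13 alkene into conjugation; the aldehyde is used at once.

Step 15
Reactants: 19 4-methylfuran-2(5H)-one
Product: 20 tert-butyldimethyl[(4-methylfuran-2-yl)oxy]silane
Conditions: TBSOTf, Et3N, CH2Cl2, 0 °C
Reagents that add atoms: tert-butyldimethylsilyl triflate, CC(C)(C)[Si](C)(C)OS(=O)(=O)C(F)(F)F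
Why: Soft enolization of the butenolide at C5 and O-silylation give the aromatic 2-silyloxyfuran, with the methyl group remaining on C4.

Step 16
Reactants: 18 (14S)-14-(4-methoxybenzyloxy)-6α,8α,18-tris(tert-butyldimethylsilyloxy)labd-13(16)-en-15-al; 20 tert-butyldimethyl[(4-methylfuran-2-yl)oxy]silane
Product: 21 (14S,15R,5′R) aldol adduct: 14-O-(4-methoxybenzyl) tris-silyl ether of the target
Conditions: MgBr2·OEt2 (3 equiv), CH2Cl2, −78 → −20 °C; then aq. NH4Cl
Reagents that add atoms: none
Why: MgBr2 binds the aldehyde oxygen and the C14 ether oxygen of 18 in a five-membered chelate, C5 of the silyloxyfuran attacks the activated carbonyl through an open transition state, and loss of the silyl group from the oxocarbenium intermediate releases the conjugated lactone. The closest known reaction type is the Lewis acid-mediated vinylogous Mukaiyama aldol addition of 2-silyloxyfurans to α-alkoxy aldehydes. No ring is closed: the butenolide arrives intact with the nucleophile and only the C15–C5′ bond is made. C15 is set by the Cram chelate, the furan approaching the carbonyl face on the side of the C14 hydrogen and away from the C13 alkenyl substituent, which gives the 14,15-syn arrangement (15R). C5′ is set by the mutual orientation of furan and aldehyde in the open transition state, which for Lewis acid-promoted silyloxyfuran additions normally places the ring oxygen and the new hydroxyl syn (threo, 5′R). The step needs chemoselectivity (the silyloxyfuran is far more nucleophilic than the C13 methylene and reacts only at C5, so the methyl ends on C4′), chelation over Felkin–Anh control (secured by the benzyl-type ether and the bidentate magnesium salt in a non-coordinating solvent) and threo simple diastereoselection, which is the least certain element.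

Step 17
Reactants: 21 (14S,15R,5′R) aldol adduct
Product: 22 6,8,18-tris-O-(tert-butyldimethylsilyl) ether of the target
Conditions: DDQ, CH2Cl2/pH 7 buffer, 0 °C → rt
Reagents that add atoms: none
Why: Oxidative cleavage of the electron-rich 4-methoxybenzyl ether by DDQ in wet solvent frees the C14 hydroxyl without affecting the silyl ethers, the butenolide or the 1,1-disubstituted alkene.

Step 18
Reactants: 22 6,8,18-tris-O-(tert-butyldimethylsilyl) ether of the target
Product: 23 target compound CNP0301623.1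
Conditions: HF·pyridine, pyridine, THF, 0 °C → rt
Reagents that add atoms: none
Why: Buffered fluoride desilylation removes the primary, secondary and (most slowly) tertiary silyl ethers without opening or epimerizing the butenolide or ionizing the allylic diol.

**Compound list**

1 | larixol (labda-8(17),14-diene-6α,13S-diol) | C=C[C@@](C)(O)CC[C@@H]1[C@@]2(C)CCCC(C)(C)[C@@H]2[C@@H](O)CC1=C | starting material
2 | 6α-hydroxy-14,15-dinorlabd-8(17)-en-13-one | CC(=O)CC[C@@H]1[C@@]2(C)CCCC(C)(C)[C@@H]2[C@@H](O)CC1=C | intermediate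
3 | 13,13-ethylenedioxy-14,15-dinorlabd-8(17)-en-6α-ol | CC3(OCCO3)CC[C@@H]1[C@@]2(C)CCCC(C)(C)[C@@H]2[C@@H](O)CC1=C | intermediate
4 | 8α,17-epoxy-13,13-ethylenedioxy-14,15-dinorlabdan-6α-ol | CC3(OCCO3)CC[C@@H]1[C@@]2(C)CCCC(C)(C)[C@@H]2[C@@H](O)C[C@@]1(C4)O4 | intermediate
5 | 13,13-ethylenedioxy-14,15-dinorlabdane-6α,8α-diol | CC3(OCCO3)CC[C@@H]1[C@@]2(C)CCCC(C)(C)[C@@H]2[C@@H](O)C[C@@]1(C)O | intermediate
6 | 6-O-diethylsilyl ether of 5 (formed in the flask in step 5) | CC3(OCCO3)CC[C@@H]1[C@@]2(C)CCCC(C)(C)[C@@H]2[C@@H](O[SiH](CC)CC)C[C@@]1(C)O | intermediate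
7 | 6α-O,18-C-diethylsilylene-bridged oxasilinane (formed in the flask in step 5) | CC4(OCCO4)CC[C@@H]1[C@@]2(C)CCC[C@]3(C)[C@@H]2[C@@H](O[Si](CC)(CC)C3)C[C@@]1(C)O | intermediate
8 | 13,13-ethylenedioxy-14,15-dinorlabdane-6α,8α,18-triol | CC3(OCCO3)CC[C@@H]1[C@@]2(C)CCC[C@@](C)(CO)[C@@H]2[C@@H](O)C[C@@]1(C)O | intermediate
9 | 6α,8α,18-tris(tert-butyldimethylsilyloxy)-13,13-ethylenedioxy-14,15-dinorlabdane | CC3(OCCO3)CC[C@@H]1[C@@]2(C)CCC[C@@](C)(CO[Si](C)(C)C(C)(C)C)[C@@H]2[C@@H](O[Si](C)(C)C(C)(C)C)C[C@@]1(C)O[Si](C)(C)C(C)(C)C | intermediate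
10 | 6α,8α,18-tris(tert-butyldimethylsilyloxy)-14,15-dinorlabdan-13-one | CC(=O)CC[C@@H]1[C@@]2(C)CCC[C@@](C)(CO[Si](C)(C)C(C)(C)C)[C@@H]2[C@@H](O[Si](C)(C)C(C)(C)C)C[C@@]1(C)O[Si](C)(C)C(C)(C)C | intermediate
11 | triethyl phosphonoacetate | CCOC(=O)CP(=O)(OCC)OCC | starting material
12 | ethyl (13E)-6α,8α,18-tris(tert-butyldimethylsilyloxy)labd-13-en-15-oate | CCOC(=O)/C=C(\C)CC[C@@H]1[C@@]2(C)CCC[C@@](C)(CO[Si](C)(C)C(C)(C)C)[C@@H]2[C@@H](O[Si](C)(C)C(C)(C)C)C[C@@]1(C)O[Si](C)(C)C(C)(C)C | intermediate
13 | (13E)-6α,8α,18-tris(tert-butyldimethylsilyloxy)labd-13-en-15-ol | OC/C=C(\C)CC[C@@H]1[C@@]2(C)CCC[C@@](C)(CO[Si](C)(C)C(C)(C)C)[C@@H]2[C@@H](O[Si](C)(C)C(C)(C)C)C[C@@]1(C)O[Si](C)(C)C(C)(C)C | intermediate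
14 | (13R,14R)-13,14-epoxy-6α,8α,18-tris(tert-butyldimethylsilyloxy)labdan-15-ol | OC[C@H]3O[C@]3(C)CC[C@@H]1[C@@]2(C)CCC[C@@](C)(CO[Si](C)(C)C(C)(C)C)[C@@H]2[C@@H](O[Si](C)(C)C(C)(C)C)C[C@@]1(C)O[Si](C)(C)C(C)(C)C | intermediate
15 | (14S)-6α,8α,18-tris(tert-butyldimethylsilyloxy)labd-13(16)-ene-14,15-diol | C=C(CC[C@@H]1[C@@]2(C)CCC[C@@](C)(CO[Si](C)(C)C(C)(C)C)[C@@H]2[C@@H](O[Si](C)(C)C(C)(C)C)C[C@@]1(C)O[Si](C)(C)C(C)(C)C)[C@H](O)CO | intermediate
16 | 14,15-O-(4-methoxybenzylidene) acetal of 15 (epimers at the acetal carbon) | C=C(CC[C@@H]1[C@@]2(C)CCC[C@@](C)(CO[Si](C)(C)C(C)(C)C)[C@@H]2[C@@H](O[Si](C)(C)C(C)(C)C)C[C@@]1(C)O[Si](C)(C)C(C)(C)C)[C@H]3COC(c4ccc(OC)cc4)O3 | intermediate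
17 | (14S)-14-(4-methoxybenzyloxy)-6α,8α,18-tris(tert-butyldimethylsilyloxy)labd-13(16)-en-15-ol | C=C(CC[C@@H]1[C@@]2(C)CCC[C@@](C)(CO[Si](C)(C)C(C)(C)C)[C@@H]2[C@@H](O[Si](C)(C)C(C)(C)C)C[C@@]1(C)O[Si](C)(C)C(C)(C)C)[C@H](OCc3ccc(OC)cc3)CO | intermediate
18 | (14S)-14-(4-methoxybenzyloxy)-6α,8α,18-tris(tert-butyldimethylsilyloxy)labd-13(16)-en-15-al | C=C(CC[C@@H]1[C@@]2(C)CCC[C@@](C)(CO[Si](C)(C)C(C)(C)C)[C@@H]2[C@@H](O[Si](C)(C)C(C)(C)C)C[C@@]1(C)O[Si](C)(C)C(C)(C)C)[C@H](OCc3ccc(OC)cc3)C=O | intermediate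
19 | 4-methylfuran-2(5H)-one | CC1=CC(=O)OC1 | starting material
20 | tert-butyldimethyl[(4-methylfuran-2-yl)oxy]silane | Cc1coc(O[Si](C)(C)C(C)(C)C)c1 | intermediate
21 | (14S,15R,5′R) aldol adduct, 14-O-(4-methoxybenzyl) tris-silyl ether of the target | C=C(CC[C@@H]1[C@@]2(C)CCC[C@@](C)(CO[Si](C)(C)C(C)(C)C)[C@@H]2[C@@H](O[Si](C)(C)C(C)(C)C)C[C@@]1(C)O[Si](C)(C)C(C)(C)C)[C@H](OCc3ccc(OC)cc3)[C@@H](O)[C@@H]3OC(=O)C=C3C | intermediate
22 | 6,8,18-tris-O-(tert-butyldimethylsilyl) ether of the target | C=C(CC[C@@H]1[C@@]2(C)CCC[C@@](C)(CO[Si](C)(C)C(C)(C)C)[C@@H]2[C@@H](O[Si](C)(C)C(C)(C)C)C[C@@]1(C)O[Si](C)(C)C(C)(C)C)[C@H](O)[C@@H](O)[C@@H]3OC(=O)C=C3C | intermediate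
23 | CNP0301623.1, (14S,15R)-6α,8α,14,15,18-pentahydroxylabd-13(16)-en-15-yl butenolide (5′R, 4′-methyl) | C=C(CC[C@@H]1[C@@]2(C)CCC[C@@](C)(CO)[C@@H]2[C@@H](O)C[C@@]1(C)O)[C@H](O)[C@@H](O)[C@@H]1OC(=O)C=C1C | target

**Step count**

Total: 18 steps. Longest linear sequence: 17 steps (steps 1–14 and 16–18); step 15 prepares the silyloxyfuran separately.

**Steps most likely to fail**

Step 5. The rhodium-bound silicon may fail to reach the neopentyl C18–H bond, or the hydrosilyl ether may be consumed by redistribution or by reaction at the free tertiary 8-hydroxyl, so that no C–Si bond forms. The fallback sets out from 5 and returns at 8, attacking the same C–H bond with an oxygen radical instead of a metal. Compound 5 would be peracetylated (Ac2O, DMAP, pyridine, 60 °C) to the 6,8-diacetate F1, and the secondary 6-acetate removed selectively (K2CO3, MeOH, rt; the tertiary acetate is inert) to give the 8-monoacetate F2. The hypoiodite reaction (PhI(OAc)2, I2, cyclohexane, visible light) should then let the 6α-alkoxy radical abstract hydrogen from C18 through a six-membered transition state and close the 6α,18-epoxide F3. Oxidation of the ether CH2 (RuCl3 cat., NaIO4, CCl4/MeCN/H2O) would give the 18,6α-lactone F4, and LiAlH4 would reduce the lactone and cleave the acetate in one operation to give triol 8.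

Step 11. Proton loss may occur from C12 instead of C16, or isopropoxide may capture C13, so that the 13(16)-ene-14,15-diol is not formed cleanly. The fallback sets out from ketone 10 and returns at acetal 16, building the same unit by alkenyl–aldehyde coupling. Kinetic enolization (KN(SiMe3)2, PhNTf2, THF, −78 °C) would give the terminal enol triflate F5. Nozaki–Hiyama–Kishi coupling with 2-(4-methoxybenzyloxy)acetaldehyde (CrCl2, cat. NiCl2, DMF) would give the allylic alcohol F6 as both C14 epimers, and Dess–Martin oxidation the enone F7. Corey–Bakshi–Shibata reduction with the (S)-oxazaborolidine and BH3·SMe2, assuming the branched alkenyl group acts as the larger substituent, should give the (14S)-alcohol F8. Anhydrous DDQ (4 Å sieves, CH2Cl2) would then cyclize the benzyl ether onto the neighbouring hydroxyl to give acetal 16.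

Step 16. Simple diastereoselection at C5′ may be poor (erythro adduct), or the β,γ-unsaturated aldehyde may enolize toward the conjugated isomer before the C–C bond forms.

**Further compounds**

F1 | step 5 | 6,8-diacetate of 5 | CC3(OCCO3)CC[C@@H]1[C@@]2(C)CCCC(C)(C)[C@@H]2[C@@H](OC(C)=O)C[C@@]1(C)OC(C)=O
F2 | step 5 | 8-monoacetate of 5 | CC3(OCCO3)CC[C@@H]1[C@@]2(C)CCCC(C)(C)[C@@H]2[C@@H](O)C[C@@]1(C)OC(C)=O
F3 | step 5 | 8α-acetoxy-6α,18-epoxy-13,13-ethylenedioxy-14,15-dinorlabdane | CC4(OCCO4)CC[C@@H]1[C@@]2(C)CCC[C@]3(C)[C@@H]2[C@@H](OC3)C[C@@]1(C)OC(C)=O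
F4 | step 5 | 8α-acetoxy-13,13-ethylenedioxy-14,15-dinorlabdan-18,6α-olide | CC4(OCCO4)CC[C@@H]1[C@@]2(C)CCC[C@]3(C)[C@@H]2[C@@H](OC3=O)C[C@@]1(C)OC(C)=O
F5 | step 11 | 13(16)-en-13-yl triflate of 10 | C=C(OS(=O)(=O)C(F)(F)F)CC[C@@H]1[C@@]2(C)CCC[C@@](C)(CO[Si](C)(C)C(C)(C)C)[C@@H]2[C@@H](O[Si](C)(C)C(C)(C)C)C[C@@]1(C)O[Si](C)(C)C(C)(C)C
F6 | step 11 | 15-(4-methoxybenzyloxy)-6α,8α,18-tris(tert-butyldimethylsilyloxy)labd-13(16)-en-14-ol (both C14 epimers) | C=C(CC[C@@H]1[C@@]2(C)CCC[C@@](C)(CO[Si](C)(C)C(C)(C)C)[C@@H]2[C@@H](O[Si](C)(C)C(C)(C)C)C[C@@]1(C)O[Si](C)(C)C(C)(C)C)C(O)COCc3ccc(OC)cc3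
F7 | step 11 | 15-(4-methoxybenzyloxy)-6α,8α,18-tris(tert-butyldimethylsilyloxy)labd-13(16)-en-14-one | C=C(CC[C@@H]1[C@@]2(C)CCC[C@@](C)(CO[Si](C)(C)C(C)(C)C)[C@@H]2[C@@H](O[Si](C)(C)C(C)(C)C)C[C@@]1(C)O[Si](C)(C)C(C)(C)C)C(=O)COCc3ccc(OC)cc3
F8 | step 11 | (14S)-15-(4-methoxybenzyloxy)-6α,8α,18-tris(tert-butyldimethylsilyloxy)labd-13(16)-en-14-ol | C=C(CC[C@@H]1[C@@]2(C)CCC[C@@](C)(CO[Si](C)(C)C(C)(C)C)[C@@H]2[C@@H](O[Si](C)(C)C(C)(C)C)C[C@@]1(C)O[Si](C)(C)C(C)(C)C)[C@H](O)COCc3ccc(OC)cc3
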